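In a one-step world, partner meets a fixed stock of intermediate and the rate of making target follows c(partner) at order one. In the opposite extreme, intermediate is used as fast as starting material supplies it, so the rate is that supply and partner has order zero. The real flask must lie between these, and its position depends on how far the intermediate pool has adjusted.

common to all: starting material 0.020 M; free catalyst 1.3 mol%; impurity 74 µM

| charge | partner | remark |
|---|---|---|
| violet | 1.1 equiv | the very flask that is asked about, followed so far |
| red | 2.2 equiv | run made earlier |
| flask | 1.10 equiv |  |

violet run (percent of the starting material charged)

| time / s | target / % | starting material / % |
|---|---|---|
| 12.0 | 11.6 | 74.2 |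
| 30.0 | 34.2 | 51.9 |
| 60.0 | 59.9 | 26.2 |
| 90.0 | 74.2 | 12.3 |

red run (percent of the starting material charged)

| time / min | target / % | starting material / % |
|---|---|---|
| 0.667 | 53.1 | 38.8 |
| 1.33 | 81.3 | 16.0 |
| 2.00 | 89.0 | 6.3 |
| 3.00 | 95.7 | 2.9 |

(standard deviation of a reading: 1 percentage point)

- apparent order in partner when 50% of the starting material are converted (percent change of the rate of making target for one percent more partner charged)

- what may be going on: starting material + free catalyst -> free catalyst + intermediate; partner + free catalyst + intermediate -> free catalyst + target; free catalyst + impurity -> spent catalyst; intermediate -> side product

In the violet run, the fraction of starting material left gives a constant of 0.0223 /s. The red run, with twice the partner, gives 0.0237 /s, so the readings show little effect of partner on supply. Half conversion in violet falls near 30.0 s, where 13.9% is unaccounted for and is read as intermediate. Target in violet gains 48 percentage points between 12.0 s and 60.0 s. Dividing that gain by the time and the pool gives 0.0724 /s, the clearing constant: the pseudo-first-order fraction of the pool turned into target per second.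

Now let x be the clearing constant times the elapsed time. The fraction of the gap to the pool's steady level still open is then exp(−x), and with supply, partner and free catalyst held steady the order is x·exp(−x)/(1−exp(−x)), which runs from one at short times towards zero at long ones. Here x in violet is 2.17, larger than one, and 11.4% of that gap is left. This reckoning gives an order of 0.279. The forecast is lower, at 0.23, holding that “More partner mainly lowers the intermediate pool and barely raises the rate”.

The flask gives 0.23, and at 0.508 min intermediate is made at 0.953 of the rate at which it is used.

    starting material + free catalyst → free catalyst + intermediate (k = 120 /M/s)
    partner + free catalyst + intermediate → free catalyst + target (k = 32000 /M²/s)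
    free catalyst + impurity → spent catalyst (k = 4400 /M/s)
    intermediate → side product (k = 0.00620 /s)

At 4.00 min, partner in the flask stands at 18% of its charge and free catalyst at 71.5%, the same as at 0.400 min, which scales the clearing constant to 0.0192 /s. Adding the side step's 0.0062 /s and taking starting material at 0.467% and intermediate at 0.843% gives making over use of 0.486, and the flask stands at 0.410.

(The runs come from a simulation for substances that don't exist, and the scatter is random.)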